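**Strategy.** The indole is disconnected at the C2–C3 bond of the pyrrole ring, exploiting that C2 bears bromine and C3 a CH2–N arm. An ortho-isocyano (E)-N-styrylphthalimide, carrying both benzenoid bromines (future C5 and C6), is treated with Bu3SnH: the stannyl radical adds to the isocyanide carbon (future C2) and the imidoyl radical closes onto the enimide alkene, so that one operation builds the pyrrole ring, installs the C3 CH2N carbon at the correct oxidation level and leaves a C2–Sn bond for later ipso-bromination. The precursor comes from 3,4-dibromoaniline by ortho-iodination, N-formylation, Heck coupling with N-vinylphthalimide and formamide dehydration.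

Key step: step 5

Remark: the target has no stereocentre, the E geometry of 5 and 6 is consumed in step 5, and stannane 8, expected to be labile to acid and silica gel, is carried into step 6 as crude material.

Step 1
Reactants: 1 3,4-dibromoaniline
Product: 2 4,5-dibromo-2-iodoaniline
Conditions: NIS (1.0 equiv), DMF, 0 °C → rt, dark
Reagents that add atoms: N-iodosuccinimide, O=C1CCC(=O)N1I
Why: Electrophilic aromatic iodination directed by the amino group, in which the para position is blocked by bromine and the ortho position C2 is flanked by NH2 and Br, so iodine should enter at the open ortho position C6.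

Step 2
Reactants: 2 4,5-dibromo-2-iodoaniline
Product: 3 N-(4,5-dibromo-2-iodophenyl)formamide
Conditions: HCO2H/Ac2O (premixed, 55 °C), then 2, THF, 0 °C → rt
Reagents that add atoms: acetic formic anhydride (formed in the flask from formic acid and acetic anhydride), CC(=O)OC=O
Why: N-Formylation by a mixed anhydride, whose formyl carbonyl is the more electrophilic and less hindered one and should therefore acylate even this weakly nucleophilic, ortho-substituted aniline selectively.

Step 3
Reactants: 3 N-(4,5-dibromo-2-iodophenyl)formamide; 4 N-vinylphthalimide (2-ethenylisoindoline-1,3-dione)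
Product: 5 N-{4,5-dibromo-2-[(E)-2-(1,3-dioxoisoindolin-2-yl)ethenyl]phenyl}formamide
Conditions: 4 (1.5 equiv), Pd(OAc)2 (5 mol %), Bu4NCl (1 equiv), KOAc (2.5 equiv), DMF, 70 °C
Reagents that add atoms: none
Why: Mizoroki–Heck reaction under ligand-free, chloride-rich conditions, in which zerovalent palladium inserts into C–I well before C–Br at this temperature, the neutral pathway arylates the terminal carbon of the enimide, and syn insertion followed by syn β-hydride elimination gives the E alkene.

Step 4
Reactants: 5 N-{4,5-dibromo-2-[(E)-2-(1,3-dioxoisoindolin-2-yl)ethenyl]phenyl}formamide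
Product: 6 (E)-2-[2-(4,5-dibromo-2-isocyanophenyl)ethenyl]isoindoline-1,3-dione
Conditions: POCl3 (1.3 equiv), Et3N (5 equiv), CH2Cl2, 0 °C
Reagents that add atoms: none
Why: Dehydration of a formanilide to the isocyanide by O-phosphorylation and amine-induced elimination, conditions under which the enimide and the aryl bromides are inert.

Step 5
Reactants: 6 (E)-2-[2-(4,5-dibromo-2-isocyanophenyl)ethenyl]isoindoline-1,3-dione
Product: 8 2-{[5,6-dibromo-2-(tributylstannyl)-1H-indol-3-yl]methyl}isoindoline-1,3-dione, via 3H-indole tautomer 7 (not isolated)
Conditions: Bu3SnH (1.05 equiv), 2,2′-azobis(4-methoxy-2,4-dimethylvaleronitrile) (0.1 equiv), degassed PhMe (0.02 M), 35 °C; concentrated and used crude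
Reagents that add atoms: tributyltin hydride, CCCC[SnH](CCCC)CCCC
Why: The tributylstannyl radical released by the low-temperature azo initiator adds to the isocyanide carbon of 6 to give an α-stannyl imidoyl radical, which attacks the arene-bound alkene carbon and forms the C2–C3 bond; the exocyclic radical, stabilized by the imide nitrogen, takes hydrogen from Bu3SnH to give 3H-indole 7 and a new stannyl radical, and 7 tautomerizes to aromatic 8. This is the known tin-mediated radical cyclization of 2-alkenylaryl isocyanides to 2-stannylindoles (Fukuyama indole synthesis). The pyrrole ring closes in the 5-exo-trig mode. No stereocentre is retained, since the C3 centre of 7 is formed racemic and is erased by the tautomerization. The step needs 5-exo over 6-endo closure, which the substrate secures because attack at the inner alkene carbon is the kinetically preferred five-membered closure and leaves the radical next to the phthalimide nitrogen. It also needs stannyl attack at the isocyanide in preference to bromine abstraction from the two aryl C–Br bonds, which should be secured by the faster addition to the isocyanide, by running at 35 °C instead of 80 °C, and by limiting Bu3SnH to about one equivalent so that no chain carrier remains once 6 is consumed.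

Step 6
Reactants: 8 2-{[5,6-dibromo-2-(tributylstannyl)-1H-indol-3-yl]methyl}isoindoline-1,3-dione
Product: 9 2-[(2,5,6-tribromo-1H-indol-3-yl)methyl]isoindoline-1,3-dione
Conditions: Br2 (1.0 equiv), CH2Cl2, −78 °C
Reagents that add atoms: bromine, BrBr
Why: Electrophilic ipso-bromodestannylation, in which bromine attacks the stannylated C2 (positive charge stabilized by the C–Sn bond) much faster than any C–H position of the doubly brominated, C3-blocked indole, and Bu3SnBr departs.

Step 7
Reactants: 9 2-[(2,5,6-tribromo-1H-indol-3-yl)methyl]isoindoline-1,3-dione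
Product: 10 2-[(2,5,6-tribromo-1-methyl-1H-indol-3-yl)methyl]isoindoline-1,3-dione
Conditions: MeI (1.5 equiv), Cs2CO3 (1.5 equiv), DMF, 0 °C → rt
Reagents that add atoms: iodomethane, CI
Why: SN2 N-alkylation of the indole nitrogen, made more acidic by the three bromines, under mild anhydrous carbonate base that the N-substituted phthalimide tolerates and that keeps the indolide concentration low.

Step 8
Reactants: 10 2-[(2,5,6-tribromo-1-methyl-1H-indol-3-yl)methyl]isoindoline-1,3-dione
Product: 11 (2,5,6-tribromo-1-methyl-1H-indol-3-yl)methanamine
Conditions: N2H4·H2O (3 equiv), EtOH, 60 °C; amine used at once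
Reagents that add atoms: none
Why: Ing–Manske hydrazinolysis of the Gabriel-type phthalimide, in which hydrazine opens the imide and recloses to phthalhydrazide to release the primary amine, while the unactivated aryl and C2 bromides do not undergo substitution.

Step 9
Reactants: 11 (2,5,6-tribromo-1-methyl-1H-indol-3-yl)methanamine
Product: 13 2,5,6-tribromo-1-methylgramine, via N-monomethyl amine 12 (not isolated)
Conditions: aq. HCHO (37 %, 6 equiv), NaBH(OAc)3 (4 equiv), ClCH2CH2Cl, rt
Reagents that add atoms: formaldehyde, C=O
Why: Twofold reductive amination (iminium formation and hydride transfer, repeated through secondary amine 12) at room temperature without strong acid, so the gramine-type C3–CH2–N bond and the three C–Br bonds should stay intact.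

**Compound list**

1 | 3,4-dibromoaniline | Nc1ccc(Br)c(Br)c1 | starting material
2 | 4,5-dibromo-2-iodoaniline | Nc1cc(Br)c(Br)cc1I | intermediate
3 | N-(4,5-dibromo-2-iodophenyl)formamide | O=CNc1cc(Br)c(Br)cc1I | intermediate
4 | N-vinylphthalimide (2-ethenylisoindoline-1,3-dione) | C=CN1C(=O)c2ccccc2C1=O | starting material
5 | N-{4,5-dibromo-2-[(E)-2-(1,3-dioxoisoindolin-2-yl)ethenyl]phenyl}formamide | O=CNc1cc(Br)c(Br)cc1/C=C/N1C(=O)c2ccccc2C1=O | intermediate
6 | (E)-2-[2-(4,5-dibromo-2-isocyanophenyl)ethenyl]isoindoline-1,3-dione | [C-]#[N+]c1cc(Br)c(Br)cc1/C=C/N1C(=O)c2ccccc2C1=O | intermediate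
7 | 2-{[5,6-dibromo-2-(tributylstannyl)-3H-indol-3-yl]methyl}isoindoline-1,3-dione (racemic, not isolated) | CCCC[Sn](CCCC)(CCCC)C1=Nc2cc(Br)c(Br)cc2C1CN1C(=O)c2ccccc2C1=O | intermediate
8 | 2-{[5,6-dibromo-2-(tributylstannyl)-1H-indol-3-yl]methyl}isoindoline-1,3-dione | CCCC[Sn](CCCC)(CCCC)c1[nH]c2cc(Br)c(Br)cc2c1CN1C(=O)c2ccccc2C1=O | intermediate
9 | 2-[(2,5,6-tribromo-1H-indol-3-yl)methyl]isoindoline-1,3-dione | O=C1c2ccccc2C(=O)N1Cc1c(Br)[nH]c2cc(Br)c(Br)cc12 | intermediate
10 | 2-[(2,5,6-tribromo-1-methyl-1H-indol-3-yl)methyl]isoindoline-1,3-dione | O=C1c2ccccc2C(=O)N1Cc1c(Br)n(C)c2cc(Br)c(Br)cc12 | intermediate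
11 | (2,5,6-tribromo-1-methyl-1H-indol-3-yl)methanamine | NCc1c(Br)n(C)c2cc(Br)c(Br)cc12 | intermediate
12 | N-methyl-1-(2,5,6-tribromo-1-methyl-1H-indol-3-yl)methanamine (not isolated) | CNCc1c(Br)n(C)c2cc(Br)c(Br)cc12 | intermediate
13 | 2,5,6-tribromo-1-methylgramine | CN(C)Cc1c(Br)n(C)c2cc(Br)c(Br)cc12 | target

**Total step count:** 9 steps.
**Longest linear sequence:** 9 steps, from 1 to 13; 4 is used as purchased.

**Steps most likely to fail**

Step 5. Stannyl radicals may abstract bromine from the aryl C–Br bonds in competition with addition to the isocyanide, leading to hydrodebromination and aryl-radical side reactions; some 6-endo closure is also conceivable. The fallback avoids radicals altogether; it sets out from 2 and returns at 9. Gabriel alkylation of potassium phthalimide with 3-bromo-1-(trimethylsilyl)prop-1-yne (DMF, rt) gives 2-[3-(trimethylsilyl)prop-2-yn-1-yl]isoindoline-1,3-dione F1. Larock heteroannulation of 2 with F1 (Pd(OAc)2, LiCl, K2CO3, DMF, 100 °C) should react at C–I and place the bulkier silyl-bearing alkyne carbon next to nitrogen, giving 2-{[5,6-dibromo-2-(trimethylsilyl)-1H-indol-3-yl]methyl}isoindoline-1,3-dione F2. Ipso-bromodesilylation of F2 with NBS (CH2Cl2, 0 °C) then gives 9.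

Step 3. The formamide N–H may engage palladium (amidate formation, N-arylation or aza-Wacker-type closure onto the new enimide) and stall turnover. The fallback makes the C–C bond before the nitrogen is acylated; it sets out from 2 and returns at 5. Heck coupling of the free iodoaniline 2 with 4 (Pd(OAc)2, P(o-tol)3, Et3N, MeCN, 80 °C) should give (E)-2-[2-(2-amino-4,5-dibromophenyl)ethenyl]isoindoline-1,3-dione F3. The doubly acylated enimide nitrogen is a poor iminium precursor, so F3 should resist cyclization onto the amine. Formylation of F3 with acetic formic anhydride (THF, 0 °C) then gives 5. This does not cure competing oxidative addition at C–Br, which would be met only by lowering temperature and catalyst loading.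

Step 6. The N–H 2-stannylindole may lose tin by adventitious protonation before halogenation, or the indole may be brominated further by excess bromine. The fallback replaces ipso substitution at C–Sn by electrophilic substitution at C2–H; it sets out from 8 and returns at 9. Deliberate protodestannylation (1 M HCl, THF, rt) gives 2-[(5,6-dibromo-1H-indol-3-yl)methyl]isoindoline-1,3-dione F4. NBS (1.0 equiv, CH2Cl2, 0 °C) should then brominate F4 at C2, the only open pyrrole position of this C3-substituted indole (through the 3-bromoindolenine and bromine migration), to give 9.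

**Further compounds**

F1 | step 5 | 2-[3-(trimethylsilyl)prop-2-yn-1-yl]isoindoline-1,3-dione | C[Si](C)(C)C#CCN1C(=O)c2ccccc2C1=O
F2 | step 5 | 2-{[5,6-dibromo-2-(trimethylsilyl)-1H-indol-3-yl]methyl}isoindoline-1,3-dione | C[Si](C)(C)c1[nH]c2cc(Br)c(Br)cc2c1CN1C(=O)c2ccccc2C1=O
F3 | step 3 | (E)-2-[2-(2-amino-4,5-dibromophenyl)ethenyl]isoindoline-1,3-dione | Nc1cc(Br)c(Br)cc1/C=C/N1C(=O)c2ccccc2C1=O
F4 | step 6 | 2-[(5,6-dibromo-1H-indol-3-yl)methyl]isoindoline-1,3-dione | O=C1c2ccccc2C(=O)N1Cc1c[nH]c2cc(Br)c(Br)cc12
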